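The runs were computed for an exercise; noise was put on by code.

Time comes first: the product reading stops rising by 5.00 min in the south-east run and by 4.00 min in the north run, and the flask is asked about later than both, at 15 min. So we reckon an end state, not a rate.

| setting | south-east | north | flask |
|---|---|---|---|
| substrate | 0.15 M | 0.35 M | 0.23 M |
| salt in the second phase | 1.3 equiv | 1.3 equiv | 1.30 equiv |
| spent carrier | 1.8 mol% | 1.8 mol% | 1.8 mol% |
| remark | run made earlier | run made earlier |  |
| time |  |  | 15 min |
| volume of the second phase over the first |  |  | 1.0 |

| run | time / min | product / % | crystals / % |
|---|---|---|---|
| south-east | 0.667 | 32.2 | 0.5 |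
| south-east | 1.33 | 42.5 | 0 |
| south-east | 2.50 | 50.5 | 0.2 |
| south-east | 5.00 | 52.4 | 1.0 |
| south-east | 10.0 | 52.5 | 0 |
| north | 0.833 | 66.4 | 6.7 |
| north | 2.50 | 78.9 | 23.2 |
| north | 4.00 | 80.7 | 25.0 |
| north | 6.00 | 81.6 | 24.6 |
| north | 10.0 | 79.8 | 24.6 |

(scatter of a reading: 1 percentage point)

- for product the crystals are counted in
- charges count per volume of the first phase; a concentration in a rate is the amount of a species over the volume of its own phase; every rate counts per litre of the first phase
- as a solid, counted per litre of solution: crystals
- the earlier runs hold the two phases in the same ratio of volumes as the flask asked about

* amount of product and crystals together at 15 min, in percent of the substrate charged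
* concentration of product in solution at 15 min, in percent of saturation

The bench rule says that with equivalents and loading held, a first-order loss of substrate reaches the same percent at a given time at any concentration. These runs break it, with plateaus near 52.4% in the south-east run and 80.7% in the north run. Take the negative logarithm of the fraction of substrate left, the exponent of a pseudo-first-order loss. It reads 0.743 and 1.65, a ratio of 2.22 against 2.33 for the charges. Our reading is that the exponent follows the spent carrier charged per litre, as it should if the carrier dies at its own first-order pace.

So we carry the mean of plateau exponent over spent carrier charged, the reach, 268 M⁻¹. The flask is charged with 0.00414 M of spent carrier, so its exponent is 1.11 and our own figure is 67.1%. By our reckoning that is 0.154 M in solution in the flask. The north run, which holds crystals, reads 0.196 M dissolved, more than our figure for the flask, so we expect no crystals and 78.6% of saturation.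

The forecast gives 66.5% (63% to 70%) and 78.5% (74% to 83%), slightly below our figures, on this ground: “Dying carrier fits better.”

The flask gives 66.8% and 76.9%, both inside the forecast's ranges.

    spent carrier + salt in the second phase ⇌ fresh carrier + spent salt in the second phase (K = 2.80, k = 8.00 M⁻¹ s⁻¹)
    crystals ⇌ product, rate k2*(cs2 - [product]) while solid is left; crystals form when [product] > cs2 (solubility = 0.200 M, k = 0.220 s⁻¹)
    fresh carrier → spent catalyst (k = 0.0450 s⁻¹)
    substrate + fresh carrier → product + spent carrier (k = 12.0 M⁻¹ s⁻¹)

The stop in the flask comes from the passing of fresh carrier into spent catalyst: without that step the flask stands at 100% at 15 min instead of 66.8%. In a neighbour flask charged with 1.1 mol% of spent carrier, the reach gives an exponent of 0.679, so 49.3%; that flask computes to 49.1%.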